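**Plan**
- Retrosynthetic cuts, in order: the C7 O–MOM mask, the ring B ketal mask and the C5 O–CH3 bond; C4–C4a and O1–C2 of the pyran (ring C); C6–C7 of ring A; the exocyclic bond from C6 to the acyl carbonyl; the ring B O–prenyl bond.
- Enabling feature: ring A carries oxygen on C5, C7 and C8a and the acyl group on C6. It is a 2-acylphloroglucinol, which is the Claisen fold of a 3,5,7-triketo ester. The starter unit is the ring B arylglyoxylyl group, with the carbonyl next to ring B masked as a dimethyl ketal.
- Forward order: ring B is bought. The eight-carbon chain is joined by acylating the trianion of methyl 3,5-dioxohexanoate with the ketal ester. Ring A then closes by Claisen condensation, and ring C closes last through the para oxygen.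
- The two ortho hydroxyls of the symmetric ring A are told apart by mono-MOM protection before ring C is made. Chelation of the remaining hydroxyl steers the rearrangement, so the free OH ends at C5 and is methylated there.
- Stereochemistry: the target has no stereocentre. The C3=C4 alkene is cis by ring constraint, and the prenyl alkene has no E/Z isomers.

Key step: step 5

Assumption: ficucaricone C is taken as the open 1,2-diketone as drawn. The cyclic hemiketal that its C7 hydroxyl can form with the distal carbonyl is regarded as a tautomer in equilibrium with it.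

Step 1
Reactants: 1 4-hydroxyphenylglyoxylic acid
Product: 2 methyl 2-(4-hydroxyphenyl)-2,2-dimethoxyacetate
Conditions: HC(OMe)3 (4 equiv), MeOH, H2SO4 (cat.), reflux; then NaHCO3
Reagents that add atoms: methanol, CO; trimethyl orthoformate, COC(OC)OC
Why: Fischer esterification and orthoformate-driven ketalisation of the activated α-keto carbonyl run together in acidic methanol, and both are placed before the acid-sensitive prenyl ether exists.

Step 2
Reactants: 2 methyl 2-(4-hydroxyphenyl)-2,2-dimethoxyacetate; 3 prenyl bromide (1-bromo-3-methylbut-2-ene)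
Product: 4 methyl 2,2-dimethoxy-2-[4-(3-methylbut-2-enyloxy)phenyl]acetate
Conditions: K2CO3, DMF, rt
Reagents that add atoms: none
Why: Williamson ether synthesis at the only acidic site, the phenol, under conditions to which the ester and the ketal are inert.

Step 3
Reactants: 5 dehydroacetic acid (3-acetyl-4-hydroxy-6-methyl-2H-pyran-2-one)
Product: 6 methyl 3,5-dioxohexanoate
Conditions: Mg(OMe)2, MeOH, reflux; then cold aq. HCl
Reagents that add atoms: methanol, CO
Why: Methanolysis of the pyrone lactone followed by retro-Claisen loss of the 3-acetyl group is the standard preparation of this 3,5-diketo ester.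

Step 4
Reactants: 4 methyl 2,2-dimethoxy-2-[4-(3-methylbut-2-enyloxy)phenyl]acetate; 6 methyl 3,5-dioxohexanoate
Product: 8 methyl 8,8-dimethoxy-8-[4-(3-methylbut-2-enyloxy)phenyl]-3,5,7-trioxooctanoate, via trilithium trianion 7 (not isolated)
Conditions: 6 (2 equiv), LiN(iPr)2 (6.2 equiv), THF, −78 → 0 °C; then 4, 0 °C → rt; AcOH, −78 °C; used without chromatography
Reagents that add atoms: none
Why: Crossed Claisen condensation of a polyanion, in which the terminal CH2 carbanion of 7 (last formed, most nucleophilic) attacks the non-enolisable, inductively activated ester 4 while the second equivalent of 7 takes up the proton of the more acidic product.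

Step 5
Reactants: 8 methyl 8,8-dimethoxy-8-[4-(3-methylbut-2-enyloxy)phenyl]-3,5,7-trioxooctanoate
Product: 10 2,2-dimethoxy-2-[4-(3-methylbut-2-enyloxy)phenyl]-1-(2,4,6-trihydroxyphenyl)ethanone, via 2-acylcyclohexane-1,3,5-trione 9 (not isolated)
Conditions: Mg(OMe)2 (4 equiv), MeOH, reflux; then 10% aq. AcOH, 0 °C
Reagents that add atoms: none
Why: Mg(OMe)2 turns 8 into a magnesium-chelated polyenolate whose carbon between the C5 and C7 carbonyls (octanoate C6) adds to the ester carbonyl C1, and loss of methoxide gives trione 9, which enolises irreversibly to the aromatic triol. The reaction type is the intramolecular Claisen (Dieckmann-type) condensation of 3,5,7-triketo esters to 2-acylphloroglucinols, the laboratory counterpart of chalcone-synthase folding. Ring A closes in the 6-exo-trig mode, and the new bond, octanoate C6–C1, becomes C6–C7 of the chromene. No stereocentre is formed. The step needs Claisen folding rather than aldol folding (C2 onto C7) or lactonisation to a 4-hydroxy-2-pyrone; the C7 carbonyl is neopentyl-like beside the quaternary ketal carbon and is tied up as a magnesium β-diketonate, and any pyrone is reopened by methoxide and returned to 8. The ketal also keeps the carbonyl next to ring B out of every enolisation and addition.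

Step 6
Reactants: 10 2,2-dimethoxy-2-[4-(3-methylbut-2-enyloxy)phenyl]-1-(2,4,6-trihydroxyphenyl)ethanone; 11 3-chloro-3-methylbut-1-yne
Product: 12 1-[2,6-dihydroxy-4-(2-methylbut-3-yn-2-yloxy)phenyl]-2,2-dimethoxy-2-[4-(3-methylbut-2-enyloxy)phenyl]ethanone
Conditions: 11 (1.2 equiv), DBU (1.2 equiv), CuCl2 (1 mol %), MeCN, 0 °C → rt, N2
Reagents that add atoms: none
Why: Copper-catalysed O-propargylation of a phenol with a tertiary propargylic chloride, in which one equivalent of base ionises only the para hydroxyl (the most acidic, and the only one not hydrogen-bonded to the ketone), so the ether forms on the oxygen that becomes O1.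

Step 7
Reactants: 12 1-[2,6-dihydroxy-4-(2-methylbut-3-yn-2-yloxy)phenyl]-2,2-dimethoxy-2-[4-(3-methylbut-2-enyloxy)phenyl]ethanone
Product: 13 1-[2-hydroxy-6-(methoxymethoxy)-4-(2-methylbut-3-yn-2-yloxy)phenyl]-2,2-dimethoxy-2-[4-(3-methylbut-2-enyloxy)phenyl]ethanone
Conditions: MOMCl (1.1 equiv), iPr2NEt, CH2Cl2, 0 °C → rt
Reagents that add atoms: chloromethyl methyl ether, COCCl
Why: Mono-acetalisation of a symmetric 2,6-dihydroxyaryl ketone, where either hydroxyl gives the same product and the survivor is held in a strong hydrogen bond to the carbonyl and resists a second alkylation.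

Step 8
Reactants: 13 1-[2-hydroxy-6-(methoxymethoxy)-4-(2-methylbut-3-yn-2-yloxy)phenyl]-2,2-dimethoxy-2-[4-(3-methylbut-2-enyloxy)phenyl]ethanone
Product: 16 1-[5-hydroxy-7-(methoxymethoxy)-2,2-dimethyl-2H-chromen-6-yl]-2,2-dimethoxy-2-[4-(3-methylbut-2-enyloxy)phenyl]ethanone, via ortho-allenylphenol 14 (not isolated), via ortho-quinone methide 15 (not isolated)
Conditions: o-xylene, 140 °C, Ar
Reagents that add atoms: none
Why: Aromatic propargyl Claisen rearrangement, 1,5-hydrogen shift and oxa-6π electrocyclisation, in which the [3,3] shift should go to the less shielded carbon next to the chelated hydroxyl because only that path keeps the HO–C=C–C=O chelate conjugated in the dienone, closure through the para oxygen is the only mode that preserves the chelate, and the gem-dimethylpropargyl ether reacts well below the temperature at which the ring B prenyl ether rearranges.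

Step 9
Reactants: 16 1-[5-hydroxy-7-(methoxymethoxy)-2,2-dimethyl-2H-chromen-6-yl]-2,2-dimethoxy-2-[4-(3-methylbut-2-enyloxy)phenyl]ethanone
Product: 17 1-[5-methoxy-7-(methoxymethoxy)-2,2-dimethyl-2H-chromen-6-yl]-2,2-dimethoxy-2-[4-(3-methylbut-2-enyloxy)phenyl]ethanone
Conditions: MeI (excess), K2CO3, DMF, 40 °C
Reagents that add atoms: iodomethane, CI
Why: Williamson methylation of the chelated C5 phenol, which is the only acidic site left because the ketone has no α-hydrogen.

Step 10
Reactants: 17 1-[5-methoxy-7-(methoxymethoxy)-2,2-dimethyl-2H-chromen-6-yl]-2,2-dimethoxy-2-[4-(3-methylbut-2-enyloxy)phenyl]ethanone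
Product: 18 ficucaricone C, 1-(7-hydroxy-5-methoxy-2,2-dimethyl-2H-chromen-6-yl)-2-[4-(3-methylbut-2-enyloxy)phenyl]ethane-1,2-dione
Conditions: 2 M aq. HCl, THF, 40 °C
Reagents that add atoms: water, O
Why: Acetal hydrolysis in dilute, water-rich acid should cleave the MOM ether ortho to the carbonyl and the ketal, whose oxocarbenium ion is stabilised by the para-alkoxyphenyl group, under conditions mild enough for the aryl prenyl ether and the chromene.

**Compound list**
1 | 4-hydroxyphenylglyoxylic acid | O=C(O)C(=O)c1ccc(O)cc1 | starting material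
2 | methyl 2-(4-hydroxyphenyl)-2,2-dimethoxyacetate | COC(=O)C(OC)(OC)c1ccc(O)cc1 | intermediate
3 | prenyl bromide (1-bromo-3-methylbut-2-ene) | CC(C)=CCBr | starting material
4 | methyl 2,2-dimethoxy-2-[4-(3-methylbut-2-enyloxy)phenyl]acetate | COC(=O)C(OC)(OC)c1ccc(OCC=C(C)C)cc1 | intermediate
5 | dehydroacetic acid (3-acetyl-4-hydroxy-6-methyl-2H-pyran-2-one) | CC(=O)C1=C(O)C=C(C)OC1=O | starting material
6 | methyl 3,5-dioxohexanoate | COC(=O)CC(=O)CC(C)=O | intermediate
7 | trilithium trianion of methyl 3,5-dioxohexanoate (not isolated) | [Li+].[Li+].[Li+].C=C([O-])C=C([O-])C=C([O-])OC | intermediate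
8 | methyl 8,8-dimethoxy-8-[4-(3-methylbut-2-enyloxy)phenyl]-3,5,7-trioxooctanoate | COC(=O)CC(=O)CC(=O)CC(=O)C(OC)(OC)c1ccc(OCC=C(C)C)cc1 | intermediate
9 | 2-{2,2-dimethoxy-2-[4-(3-methylbut-2-enyloxy)phenyl]acetyl}cyclohexane-1,3,5-trione (not isolated) | O=C1CC(=O)CC(=O)C1C(=O)C(OC)(OC)c1ccc(OCC=C(C)C)cc1 | intermediate
10 | 2,2-dimethoxy-2-[4-(3-methylbut-2-enyloxy)phenyl]-1-(2,4,6-trihydroxyphenyl)ethanone | COC(OC)(C(=O)c1c(O)cc(O)cc1O)c1ccc(OCC=C(C)C)cc1 | intermediate
11 | 3-chloro-3-methylbut-1-yne | C#CC(C)(C)Cl | starting material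
12 | 1-[2,6-dihydroxy-4-(2-methylbut-3-yn-2-yloxy)phenyl]-2,2-dimethoxy-2-[4-(3-methylbut-2-enyloxy)phenyl]ethanone | Oc1cc(OC(C)(C)C#C)cc(O)c1C(=O)C(OC)(OC)c1ccc(OCC=C(C)C)cc1 | intermediate
13 | 1-[2-hydroxy-6-(methoxymethoxy)-4-(2-methylbut-3-yn-2-yloxy)phenyl]-2,2-dimethoxy-2-[4-(3-methylbut-2-enyloxy)phenyl]ethanone | COCOc1cc(OC(C)(C)C#C)cc(O)c1C(=O)C(OC)(OC)c1ccc(OCC=C(C)C)cc1 | intermediate
14 | 1-[2,4-dihydroxy-6-(methoxymethoxy)-3-(3-methylbuta-1,2-dienyl)phenyl]-2,2-dimethoxy-2-[4-(3-methylbut-2-enyloxy)phenyl]ethanone (not isolated) | COCOc1cc(O)c(C=C=C(C)C)c(O)c1C(=O)C(OC)(OC)c1ccc(OCC=C(C)C)cc1 | intermediate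
15 | 4-{2,2-dimethoxy-2-[4-(3-methylbut-2-enyloxy)phenyl]acetyl}-3-hydroxy-5-(methoxymethoxy)-2-(3-methylbut-2-enylidene)cyclohexa-3,5-dien-1-one (not isolated) | COCOC1=CC(=O)C(=CC=C(C)C)C(O)=C1C(=O)C(OC)(OC)c1ccc(OCC=C(C)C)cc1 | intermediate
16 | 1-[5-hydroxy-7-(methoxymethoxy)-2,2-dimethyl-2H-chromen-6-yl]-2,2-dimethoxy-2-[4-(3-methylbut-2-enyloxy)phenyl]ethanone | Oc1c2c(cc(OCOC)c1C(=O)C(OC)(OC)c1ccc(OCC=C(C)C)cc1)OC(C)(C)C=C2 | intermediate
17 | 1-[5-methoxy-7-(methoxymethoxy)-2,2-dimethyl-2H-chromen-6-yl]-2,2-dimethoxy-2-[4-(3-methylbut-2-enyloxy)phenyl]ethanone | COc1c2c(cc(OCOC)c1C(=O)C(OC)(OC)c1ccc(OCC=C(C)C)cc1)OC(C)(C)C=C2 | intermediate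
18 | ficucaricone C | COc1c2c(cc(O)c1C(=O)C(=O)c1ccc(OCC=C(C)C)cc1)OC(C)(C)C=C2 | target

Total step count: 10. Longest linear sequence: 9 (steps 1, 2 and 4 to 10; step 3 is a one-step side branch).

**Steps most likely to fail**

**Step 5.** The polyenolate may fold in the aldol sense, with octanoate C2 adding to the C7 carbonyl followed by dehydration. Methoxide may also cut the chain by retro-Claisen cleavage at the inductively activated C7 carbonyl.

The fallback sets out from 4 and comes back at 10; ring A is bought instead of built.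
- Phloroglucinol is O-allylated (allyl bromide, K2CO3, DMF) to 1,3,5-tris(allyloxy)benzene F1.
- Monobromination (NBS, CH2Cl2, −78 → 0 °C) gives 2-bromo-1,3,5-tris(allyloxy)benzene F2.
- Exchange with n-BuLi (THF, −78 °C) gives 2,4,6-tris(allyloxy)phenyllithium F3.
- The aryllithium adds to ester 4. The hindered ketone 1-[2,4,6-tris(allyloxy)phenyl]-2,2-dimethoxy-2-[4-(3-methylbut-2-enyloxy)phenyl]ethanone F4 should resist a second addition.
- Pd(PPh3)4 with morpholine in THF removes the three monosubstituted allyl groups and gives 10. Zerovalent palladium engages these far faster than the trisubstituted prenyl ether.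

**Step 8.** The [3,3] shift may show poor positional selectivity between the two ortho carbons of the desymmetrised ring. If heating has to be prolonged, Claisen rearrangement of the ring B prenyl ether may set in.

The fallback sets out from 12 and comes back at 16; protection and annulation change places.
- Diol 12 is heated in o-xylene while ring A is still symmetric, so both ortho carbons are the same. This should give 1-(5,7-dihydroxy-2,2-dimethyl-2H-chromen-6-yl)-2,2-dimethoxy-2-[4-(3-methylbut-2-enyloxy)phenyl]ethanone F5.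
- The hydroxyls are then told apart by their surroundings. MOMCl and iPr2NEt should react at the C7 hydroxyl, which lies next to C8–H, rather than at the C5 hydroxyl wedged between C4 and the acyl group. The product is 16.

**Step 4.** Conversion may stall through proton transfer from the product to the trianion, self-condensation of the ester-bearing trianion, or slow attack on the hindered ester. Premature cyclisation of the open chain may occur during isolation.

The fallback sets out from 4 and comes back at 8; the chain is carried as a stable lactone.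
- 4-Hydroxy-6-methyl-2H-pyran-2-one is deprotonated twice with LiN(iPr)2 (THF, −78 → 0 °C) to the dilithium dianion of 4-hydroxy-6-methyl-2-pyrone F6.
- F6 is acylated at its exocyclic CH2 by ester 4 to give 6-{3,3-dimethoxy-3-[4-(3-methylbut-2-enyloxy)phenyl]-2-oxopropyl}-4-hydroxy-2H-pyran-2-one F7.
- Mg(OMe)2 in refluxing methanol opens the lactone to 8 in the flask, which then folds as in step 5.

**Further compounds**
F1 | step 5 | 1,3,5-tris(allyloxy)benzene | C=CCOc1cc(OCC=C)cc(OCC=C)c1
F2 | step 5 | 2-bromo-1,3,5-tris(allyloxy)benzene | C=CCOc1cc(OCC=C)c(Br)c(OCC=C)c1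
F3 | step 5 | 2,4,6-tris(allyloxy)phenyllithium | [Li]c1c(OCC=C)cc(OCC=C)cc1OCC=C
F4 | step 5 | 1-[2,4,6-tris(allyloxy)phenyl]-2,2-dimethoxy-2-[4-(3-methylbut-2-enyloxy)phenyl]ethanone | C=CCOc1cc(OCC=C)c(C(=O)C(OC)(OC)c2ccc(OCC=C(C)C)cc2)c(OCC=C)c1
F5 | step 8 | 1-(5,7-dihydroxy-2,2-dimethyl-2H-chromen-6-yl)-2,2-dimethoxy-2-[4-(3-methylbut-2-enyloxy)phenyl]ethanone | Oc1c2c(cc(O)c1C(=O)C(OC)(OC)c1ccc(OCC=C(C)C)cc1)OC(C)(C)C=C2
F6 | step 4 | dilithium dianion of 4-hydroxy-6-methyl-2-pyrone | [Li+].[Li+].C=C1C=C([O-])C=C([O-])O1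
F7 | step 4 | 6-{3,3-dimethoxy-3-[4-(3-methylbut-2-enyloxy)phenyl]-2-oxopropyl}-4-hydroxy-2H-pyran-2-one | O=C1C=C(O)C=C(CC(=O)C(OC)(OC)c2ccc(OCC=C(C)C)cc2)O1
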